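**Retrosynthetic overview**
- The dihydropyranone is the only ring made, and it is closed last. O1–C2 is cut back to an achiral 2'-hydroxy-α-aryl enone. Oxa-Michael closure and protonation of the resulting enolate set C3 (S) in one catalytic step.
- The hydroxy-enone comes from its tris-MOM ether. That ether is made from the tris-MOM deoxybenzoin by Mannich methylenation, which supplies C2 as a CH2 unit.
- The deoxybenzoin is cut at C3–C1', giving a Pd ketone α-arylation of a prenylated acetophenone with the B-ring aryl bromide.
- The A-ring ketone comes from 5-bromoresacetophenone (MOM protection, Stille prenylation). The B-ring bromide comes from 4-bromo-2,5-dimethoxybenzaldehyde (Baeyer–Villiger oxidation, MOM protection).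
- Both benzene rings are bought, and the stereocentre sees no reagent after it is made.

Of the quinine- and quinidine-derived squaramides, the one that protonates the C3-Re face and gives (S) is used in step 8. The sense is checked by chiral HPLC and ECD on the first run.

**Step 1**
Reactants: 1 1-(5-bromo-2,4-dihydroxyphenyl)ethan-1-one
Product: 2 1-[5-bromo-2,4-bis(methoxymethoxy)phenyl]ethan-1-one
Conditions: NaH (2.2 equiv), MOMCl (2.5 equiv), DMF, 0 °C → rt
Reagents that add atoms: chloromethyl methyl ether (MOMCl), COCCl
Why: Williamson-type O-alkylation, in which full deprotonation with NaH also engages the ketone-chelated 2-OH and the two acetals then survive the base and Pd(0) of steps 2, 5 and 6.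

**Step 2**
Reactants: 2 1-[5-bromo-2,4-bis(methoxymethoxy)phenyl]ethan-1-one
Product: 3 1-[2,4-bis(methoxymethoxy)-5-(3-methylbut-2-en-1-yl)phenyl]ethan-1-one
Conditions: Bu3SnCH2CH=CMe2 (1.3 equiv), Pd(PPh3)4 (5 mol %), DMF, 100 °C
Reagents that add atoms: tributyl(3-methylbut-2-en-1-yl)stannane, CCCC[Sn](CCCC)(CCCC)CC=C(C)C
Why: Stille coupling, whose neutral base-free conditions spare the methyl ketone and acetals while the allylic stannane transfers its unhindered CH2 terminus, so the linear prenyl group lands where the bromine marked C5 (C6 of the target).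

**Step 3**
Reactants: 4 4-bromo-2,5-dimethoxybenzaldehyde
Product: 6 4-bromo-2,5-dimethoxyphenol, via aryl formate 5 (not isolated)
Conditions: mCPBA (1.3 equiv), CH2Cl2, 0 °C → rt; aq NaHCO3 wash; then MeOH, K2CO3 (10 mol %), rt
Reagents that add atoms: 3-chloroperoxybenzoic acid (mCPBA), OOC(=O)c1cccc(Cl)c1
Why: Baeyer–Villiger (Dakin-type) oxidation, in which the electron-rich aryl group migrates in preference to hydride to give formate 5, which methanol transesterifies to the free phenol.

**Step 4**
Reactants: 6 4-bromo-2,5-dimethoxyphenol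
Product: 7 1-bromo-2,5-dimethoxy-4-(methoxymethoxy)benzene
Conditions: NaH (1.2 equiv), MOMCl (1.3 equiv), DMF, 0 °C → rt
Reagents that add atoms: chloromethyl methyl ether (MOMCl), COCCl
Why: Williamson-type O-alkylation of the sodium phenoxide, using the same acetal as on ring A so that one joint deprotection is enough later.

**Step 5**
Reactants: 3 1-[2,4-bis(methoxymethoxy)-5-(3-methylbut-2-en-1-yl)phenyl]ethan-1-one; 7 1-bromo-2,5-dimethoxy-4-(methoxymethoxy)benzene
Product: 8 1-[2,4-bis(methoxymethoxy)-5-(3-methylbut-2-en-1-yl)phenyl]-2-[2,5-dimethoxy-4-(methoxymethoxy)phenyl]ethan-1-one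
Conditions: Pd2(dba)3 (1.5 mol %), XPhos (6 mol %), NaOtBu (2.2 equiv), toluene, 80 °C
Reagents that add atoms: none
Why: Buchwald–Hartwig-type Pd-catalysed ketone α-arylation, in which the sodium enolate of the methyl ketone couples with the aryl bromide and a second arylation is stopped by the ortho-methoxy group and by immediate deprotonation of the more acidic product.

**Step 6**
Reactants: 8 1-[2,4-bis(methoxymethoxy)-5-(3-methylbut-2-en-1-yl)phenyl]-2-[2,5-dimethoxy-4-(methoxymethoxy)phenyl]ethan-1-one
Product: 10 1-[2,4-bis(methoxymethoxy)-5-(3-methylbut-2-en-1-yl)phenyl]-2-[2,5-dimethoxy-4-(methoxymethoxy)phenyl]prop-2-en-1-one, via Mannich base 9 (not isolated)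
Conditions: CH2(NMe2)2 (4 equiv), Ac2O (5 equiv), DMF, rt → 60 °C
Reagents that add atoms: N,N,N',N'-tetramethylmethanediamine, CN(C)CN(C)C
Why: Mannich methylenation, in which the iminium acetate made from the aminal and Ac2O aminomethylates the acidic benzylic CH2 to 9, whose amine is N-acetylated and lost by elimination, while masking of all three phenols excludes ring Mannich reaction and premature ring closure.

**Step 7**
Reactants: 10 1-[2,4-bis(methoxymethoxy)-5-(3-methylbut-2-en-1-yl)phenyl]-2-[2,5-dimethoxy-4-(methoxymethoxy)phenyl]prop-2-en-1-one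
Product: 11 1-[2,4-dihydroxy-5-(3-methylbut-2-en-1-yl)phenyl]-2-(4-hydroxy-2,5-dimethoxyphenyl)prop-2-en-1-one
Conditions: NaHSO4·SiO2, CH2Cl2, rt, 1–2 h; filter, concentrate below 25 °C, use at once
Reagents that add atoms: none
Why: Acid-catalysed acetal hydrolysis on a solid acid in a non-nucleophilic solvent, where phenolic MOM ethers cleave at rt, nothing present can add to the enone, the freed 2'-OH is held in a hydrogen bond to the ketone and does not add without base, and the acid is filtered off before it can attack the prenyl group.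

**Step 8**
Reactants: 11 1-[2,4-dihydroxy-5-(3-methylbut-2-en-1-yl)phenyl]-2-(4-hydroxy-2,5-dimethoxyphenyl)prop-2-en-1-one
Product: 13 (3S)-7-hydroxy-3-(4-hydroxy-2,5-dimethoxyphenyl)-6-(3-methylbut-2-en-1-yl)-2,3-dihydro-4H-chromen-4-one, via catalyst-bound enolate 12 (not isolated)
Conditions: N-[3,5-bis(trifluoromethyl)phenyl]squaramide derived from 9-amino-9-deoxy-epi-quinine or 9-amino-9-deoxy-epi-quinidine (10 mol %, pseudo-enantiomer as required for (3S)-13), CPME/CH2Cl2 4:1 (0.02 M), 4 Å MS, −30 °C; filtered cold through AcOH-washed SiO2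
Reagents that add atoms: none
Why: Proposed new method: catalytic asymmetric intramolecular oxa-Michael addition/enantioselective protonation, in which the quinuclidine takes the proton of the 2'-OH while the squaramide N–H pair replaces the internal O–H···O=C bond at the ketone oxygen, the phenoxide closes 6-endo-trig on the unsubstituted CH2 terminus (O1–C2 bond, pyranone ring) to give the squaramide-bound, geometry-fixed endocyclic enolate 12, and the quinuclidinium in the same contact ion pair returns the proton to the C3-Re face faster than an outside phenol can at high dilution, setting C3 as S under kinetic control at −30 °C, where the phenol-buffered amine does not re-enolise the hindered 2'-methoxyaryl ketone; the closest known reaction types are bifunctional amine–thiourea/squaramide phenol oxy-Michael cyclisations to chromans and flavanones (stereocentre at the β-carbon) and intermolecular sulfa-Michael/enantioselective protonation of α-substituted acrylates, whereas a C–O-forming conjugate addition whose only stereocentre comes from protonation of an α-aryl enolate, and an isoflavanone synthesis of this kind, are to my knowledge not described.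

**Compound list**
1 | 1-(5-bromo-2,4-dihydroxyphenyl)ethan-1-one | CC(=O)c1cc(Br)c(O)cc1O | starting material
2 | 1-[5-bromo-2,4-bis(methoxymethoxy)phenyl]ethan-1-one | CC(=O)c1cc(Br)c(OCOC)cc1OCOC | intermediate
3 | 1-[2,4-bis(methoxymethoxy)-5-(3-methylbut-2-en-1-yl)phenyl]ethan-1-one | CC(=O)c1cc(CC=C(C)C)c(OCOC)cc1OCOC | intermediate
4 | 4-bromo-2,5-dimethoxybenzaldehyde | O=Cc1cc(OC)c(Br)cc1OC | starting material
5 | 4-bromo-2,5-dimethoxyphenyl formate (not isolated) | O=COc1cc(OC)c(Br)cc1OC | intermediate
6 | 4-bromo-2,5-dimethoxyphenol | Oc1cc(OC)c(Br)cc1OC | intermediate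
7 | 1-bromo-2,5-dimethoxy-4-(methoxymethoxy)benzene | COCOc1cc(OC)c(Br)cc1OC | intermediate
8 | 1-[2,4-bis(methoxymethoxy)-5-(3-methylbut-2-en-1-yl)phenyl]-2-[2,5-dimethoxy-4-(methoxymethoxy)phenyl]ethan-1-one | COCOc1cc(OCOC)c(CC=C(C)C)cc1C(=O)Cc1cc(OC)c(OCOC)cc1OC | intermediate
9 | racemic 1-[2,4-bis(methoxymethoxy)-5-(3-methylbut-2-en-1-yl)phenyl]-2-[2,5-dimethoxy-4-(methoxymethoxy)phenyl]-3-(dimethylamino)propan-1-one (Mannich base, not isolated) | CN(C)CC(C(=O)c1cc(CC=C(C)C)c(OCOC)cc1OCOC)c1cc(OC)c(OCOC)cc1OC | intermediate
10 | 1-[2,4-bis(methoxymethoxy)-5-(3-methylbut-2-en-1-yl)phenyl]-2-[2,5-dimethoxy-4-(methoxymethoxy)phenyl]prop-2-en-1-one | COCOc1cc(OCOC)c(CC=C(C)C)cc1C(=O)C(=C)c1cc(OC)c(OCOC)cc1OC | intermediate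
11 | 1-[2,4-dihydroxy-5-(3-methylbut-2-en-1-yl)phenyl]-2-(4-hydroxy-2,5-dimethoxyphenyl)prop-2-en-1-one | C=C(C(=O)c1cc(CC=C(C)C)c(O)cc1O)c1cc(OC)c(O)cc1OC | intermediate
12 | 3-(4-hydroxy-2,5-dimethoxyphenyl)-6-(3-methylbut-2-en-1-yl)-2H-chromene-4,7-diol (present as the catalyst-bound enolate, drawn as the neutral enol, not isolated) | COc1cc(C2=C(O)c3cc(CC=C(C)C)c(O)cc3OC2)c(OC)cc1O | intermediate
13 | (3S)-7-hydroxy-3-(4-hydroxy-2,5-dimethoxyphenyl)-6-(3-methylbut-2-en-1-yl)-2,3-dihydro-4H-chromen-4-one | COc1cc([C@H]2COc3cc(O)c(CC=C(C)C)cc3C2=O)c(OC)cc1O | target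

**Totals**
- Total step count: 8.
- Longest linear sequence: 6 (steps 1, 2, 5, 6, 7, 8).

**Three steps most likely to fail**

(i) The new cyclisation (step 8).
- The ee may be eroded if free phenols of other substrate molecules protonate the enolate.
- The acidic 4-OH of ring A may tie up the amine catalyst.
- A small share of 11 may close 5-exo through the p-quinone methide tautomer of ring B.
- The product can racemise slowly if left with the catalyst.

The fallback uses known chemistry and sets out from 11. Et3N (20 mol %) in CH2Cl2 at rt closes it to the racemic isoflavanone F1. Preparative chiral SFC on an amylose tris(3,5-dimethylphenylcarbamate) phase separates 13 from the (3R)-enantiomer F2. DBU in THF re-equilibrates F2 to F1, which is fed back to the separation. The fallback comes back to the route at 13.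

(ii) The global MOM removal on the enone (step 7).
- The two less labile acetals need the longest acid contact.
- During that time the freed hydroxy-enone could close to racemic product.
- The prenyl group could cyclise onto the neighbouring phenol.
- The polyphenolic enone could oligomerise on concentration.

The fallback sets out from 10. MgBr2·OEt2 (CH2Cl2/Et2O, 0 °C) chelates the ketone and the flanking acetal oxygen and removes only the 2-O-MOM group, giving the bis-MOM hydroxy-enone F3. The catalyst of step 8, of the appropriate handedness, closes F3 to the (3S)-7,4'-bis-O-MOM isoflavanone F4. No acidic free phenol or quinone methide pathway is present during that closure. The two remaining acetals are then taken off with NaHSO4·SiO2 in CH2Cl2 at rt, where the ketone should not enolise. This costs one extra step and comes back to the route at 13.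

(iii) The prenyl transfer (step 2).
- It is the only step whose regiochemistry is not enforced by structure.
- Oxidative addition into the electron-rich, ortho-alkoxy bromide is slow.
- At 100 °C, α/γ scrambling or alkene migration can occur.

The fallback sets out from 2. Suzuki–Miyaura coupling with allylboronic acid pinacol ester (Pd(dppf)Cl2, K2CO3, dioxane/H2O, 80 °C) gives the 5-allyl ketone F5, for which both allyl termini lead to the same product. Cross-metathesis with excess 2-methylbut-2-ene (Grubbs II, CH2Cl2, 40 °C) converts allyl into prenyl. The fallback comes back to the route at 3.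

**Further compounds**
F1 | step 8 | racemic 7-hydroxy-3-(4-hydroxy-2,5-dimethoxyphenyl)-6-(3-methylbut-2-en-1-yl)-2,3-dihydro-4H-chromen-4-one | COc1cc(C2COc3cc(O)c(CC=C(C)C)cc3C2=O)c(OC)cc1O
F2 | step 8 | (3R)-7-hydroxy-3-(4-hydroxy-2,5-dimethoxyphenyl)-6-(3-methylbut-2-en-1-yl)-2,3-dihydro-4H-chromen-4-one | COc1cc([C@@H]2COc3cc(O)c(CC=C(C)C)cc3C2=O)c(OC)cc1O
F3 | step 7 | 1-[2-hydroxy-4-(methoxymethoxy)-5-(3-methylbut-2-en-1-yl)phenyl]-2-[2,5-dimethoxy-4-(methoxymethoxy)phenyl]prop-2-en-1-one | C=C(C(=O)c1cc(CC=C(C)C)c(OCOC)cc1O)c1cc(OC)c(OCOC)cc1OC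
F4 | step 7 | (3S)-3-[2,5-dimethoxy-4-(methoxymethoxy)phenyl]-7-(methoxymethoxy)-6-(3-methylbut-2-en-1-yl)-2,3-dihydro-4H-chromen-4-one | COc1cc([C@H]2COc3cc(OCOC)c(CC=C(C)C)cc3C2=O)c(OC)cc1OCOC
F5 | step 2 | 1-[2,4-bis(methoxymethoxy)-5-(prop-2-en-1-yl)phenyl]ethan-1-one | CC(=O)c1cc(CC=C)c(OCOC)cc1OCOC
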